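**Retrosynthetic overview**
- The α-methylene-γ-lactone is cut at O–C6 and C11–C7 in one operation, giving a ten-membered (4Z,6Z)-1,3-diene and 2-bromoacrylic acid (palladium-catalysed [3+2] carbo-acyloxylation). Only a C9 silyl ether is removed afterwards.
- Enabling feature: C6 (O-bearing, allylic to C4=C5) and C7 (C11-bearing) are adjacent carbons of the ten-membered carbocycle. The lactone is therefore the 1,2-adduct of an acrylate C–C(=O)–O unit across the C6=C7 end of a ring diene C4=C5–C6=C7, with the C8 acyloxy stereocentre next to it to steer the face.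
- The ten-membered carbocycle is closed by ring-closing metathesis at C6=C7 of an acyclic triene.
- C8/C9 come from a reagent-controlled syn-alkoxyallylboration of an epoxy aldehyde (C8–C9 bond). C1/C10 come from a Sharpless epoxidation of 8-hydroxyneryl acetate, which also supplies the 4Z alkene.
- Ring order: oxirane (step 2), ten-membered carbocycle (step 11), γ-lactone (step 12).

Key step: step 12

Remark: the SMILES encodes a cis-fused γ-lactone (H-6 and H-7 on the same face), a 4Z alkene and a trans epoxide. Locants follow germacrane numbering (C1/C10 epoxide, C4=C5, C6–O, C7–C11, C8 isobutyrate, C9 OH, C11–C13 lactone carbons). The C10 descriptor switches between R and S with the C9 substituent only through CIP priority.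

**Route**

Step 1
Reactants: 1 neryl acetate
Product: 2 (2Z,6E)-8-hydroxy-3,7-dimethylocta-2,6-dien-1-yl acetate
Conditions: SeO2 (cat.), tBuOOH, salicylic acid (cat.), CH2Cl2, rt
Reagents that add atoms: tert-butyl hydroperoxide, CC(C)(C)OO
Why: Catalytic SeO2 allylic oxidation (ene reaction, then [2,3]-sigmatropic shift) should oxidize the (E)-methyl group of the electron-rich distal alkene, the alkene next to the acetate being deactivated; no stereocentre is formed.

Step 2
Reactants: 2 (2Z,6E)-8-hydroxy-3,7-dimethylocta-2,6-dien-1-yl acetate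
Product: 3 (2R,3R)-epoxy alcohol (C1 R, C10 R)
Conditions: Ti(OiPr)4, D-(−)-diethyl tartrate, tBuOOH, 4 Å MS, CH2Cl2, −20 °C
Reagents that add atoms: tert-butyl hydroperoxide, CC(C)(C)OO
Why: Sharpless asymmetric epoxidation acts only on the allylic alcohol, and D-(−)-diethyl tartrate should give the (2R,3R)-epoxide, which sets C1 and C10 by reagent control.

Step 3
Reactants: 3 (2R,3R)-epoxy alcohol
Product: 4 epoxy aldehyde (C9 aldehyde)
Conditions: TEMPO (cat.), PhI(OAc)2, CH2Cl2, rt
Reagents that add atoms: none
Why: TEMPO/PhI(OAc)2 oxidation (oxoammonium mechanism) is neutral and stops at the aldehyde, whose quaternary α-carbon cannot epimerize.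

Step 4
Reactants: 4 epoxy aldehyde; 5 allyl 4-methoxyphenyl ether
Product: 8 syn-(8R,9S) C9 alcohol C8 4-methoxyphenyl ether, via allylborane 6 (not isolated), via borinate ester 7 (not isolated)
Conditions: 5, sBuLi, THF, −78 °C; (−)-Ipc2BOMe; BF3·OEt2; 4, −78 °C; then NaBO3·4H2O, THF–H2O, rt
Reagents that add atoms: none
Why: Brown syn-alkoxyallylboration through a chair six-membered transition state, in which the Z enol ether geometry of 6 gives the syn C8/C9 relationship and the isopinocampheyl groups from (+)-α-pinene direct attack to the Si face of the aldehyde (C9 S, C8 R), against the Felkin–Anh preference of the epoxy aldehyde.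

Step 5
Reactants: 8 syn C9 alcohol
Product: 9 C9 tert-butyldimethylsilyl ether
Conditions: TBSOTf, 2,6-lutidine, CH2Cl2, −78 °C
Reagents that add atoms: tert-butyldimethylsilyl triflate, CC(C)(C)[Si](C)(C)OS(=O)(=O)C(F)(F)F
Why: Silylation of the hindered secondary alcohol with the silyl triflate and a hindered base at low temperature should leave the epoxide intact and blocks later acyl migration and Payne rearrangement.

Step 6
Reactants: 9 C9 silyl ether
Product: 10 C8 alcohol
Conditions: (NH4)2Ce(NO3)6, pyridine, MeCN–H2O, 0 °C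
Reagents that add atoms: none
Why: Oxidative cleavage of the 4-methoxyphenyl ether (single-electron oxidation of the arene, hydrolysis to benzoquinone) frees the C8 hydroxyl with its C–O bond untouched, the pyridine buffer protecting epoxide, silyl ether and acetate.

Step 7
Reactants: 10 C8 alcohol
Product: 11 C8 isobutyrate
Conditions: (iPrCO)2O, DMAP (cat.), pyridine, CH2Cl2, 0 °C to rt
Reagents that add atoms: isobutyric anhydride, CC(C)C(=O)OC(=O)C(C)C
Why: DMAP-catalysed acylation of the only free hydroxyl installs the isobutyrate of the target with retention at C8.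

Step 8
Reactants: 11 C8 isobutyrate
Product: 12 C6 allylic alcohol
Conditions: K2CO3 (cat.), MeOH, 0 °C
Reagents that add atoms: none
Why: Base-catalysed transesterification should remove the unhindered primary allylic acetate much faster than the α-branched isobutyrate on a hindered secondary carbon.

Step 9
Reactants: 12 C6 allylic alcohol
Product: 13 (Z)-enal
Conditions: TEMPO (cat.), PhI(OAc)2, CH2Cl2, 0 °C to rt
Reagents that add atoms: none
Why: TEMPO/PhI(OAc)2 oxidation of the allylic alcohol is neutral, so the Z geometry of the neral-type enal should be retained.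

Step 10
Reactants: 13 (Z)-enal
Product: 14 acyclic triene (terminal (3Z)-diene and C7 vinyl group)
Conditions: Ph3PCH3Br, KN(SiMe3)2, THF, −78 to 0 °C
Reagents that add atoms: methyltriphenylphosphonium bromide, C[P+](c1ccccc1)(c1ccccc1)c1ccccc1.[Br-]
Why: Wittig methylenation with the salt-free ylide at low temperature should convert the aldehyde into the terminal diene faster than the ylide attacks the ester, leaving the Z trisubstituted alkene unchanged.

Step 11
Reactants: 14 acyclic triene
Product: 15 ten-membered (4Z,6Z)-diene (11-oxabicyclo[8.1.0]undeca-4,6-diene)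
Conditions: second-generation Grubbs catalyst (10 mol %), toluene (1 mM), 80 °C
Reagents that add atoms: none
Why: Ring-closing metathesis between the C7 vinyl group and the monosubstituted end of the diene under high dilution, the trisubstituted C4=C5 bond being inert, should give the new C6=C7 bond as the less strained Z isomer of the ten-membered ring.

Step 12
Reactants: 15 ten-membered (4Z,6Z)-diene; 16 2-bromoacrylic acid
Product: 19 C9-silylated α-methylene lactone, via vinylpalladium bromide 17 (not isolated), via oxapalladacycle 18 (not isolated)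
Conditions: Pd(OAc)2 (10 mol %), NaHCO3, nBu4NCl, DMF, 60 °C, slow addition of 16
Reagents that add atoms: none
Why: Proposed new method: zerovalent palladium formed from Pd(OAc)2 inserts into the C–Br bond of 16 to give 17, which adds syn across C6=C7 with C11 bonding to the less substituted diene terminus C7 and palladium moving to C6, where it is held as the η3-allyl/oxapalladacycle 18; carboxylate-to-C6 reductive elimination then closes the lactone and returns zerovalent palladium. The closest known reaction type is the Larock heteroannulation of 1,3-dienes with aryl or vinylic halides that carry a carboxylic acid, which gives cis-fused unsaturated lactones from cyclic dienes; its use with 2-bromoacrylic acid on a medium-ring diene is the new element. The γ-lactone closes in a 5-exo mode (O onto the near allyl terminus C6, the C4=C5 bond staying outside the new ring) by C–O reductive elimination from the six-membered palladacycle. C7 is controlled by C8: allylic 1,3-strain in the (6Z)-alkene holds H-8 in the alkene plane, the ring (C9) covers one face, and the palladium reagent should attack the open peripheral face that carries the C8 ester oxygen; C6 follows from syn carbopalladation and retentive C–O bond formation on the (6Z)-alkene, which places O and C11 on the same face and gives the cis ring fusion. The step needs terminus selectivity (C7 over the fully substituted C4, secured by the C4 methyl group), retention of the 4Z geometry (the tethered carboxylate should trap the allyl faster than syn–anti isomerization) and survival of the allylic isobutyrate (phosphine-free conditions, so that the electron-poor vinyl bromide outcompetes ester ionization).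

Step 13
Reactants: 19 C9-silylated α-methylene lactone
Product: 20 target CNP0110853.1
Conditions: HF·pyridine, pyridine, THF, 0 °C to rt
Reagents that add atoms: none
Why: Buffered fluoride desilylation frees the C9 hydroxyl without base, so acyl migration from O-8 to O-9, epoxide opening and conjugate addition to the α-methylene lactone should not occur.

**Compound list**

1 | neryl acetate, (2Z)-3,7-dimethylocta-2,6-dien-1-yl acetate | CC(=O)OC/C=C(/C)CCC=C(C)C | starting material
2 | (2Z,6E)-8-hydroxy-3,7-dimethylocta-2,6-dien-1-yl acetate | CC(=O)OC/C=C(/C)CC/C=C(\C)CO | intermediate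
3 | (2Z)-5-[(2R,3R)-3-(hydroxymethyl)-3-methyloxiran-2-yl]-3-methylpent-2-en-1-yl acetate | CC(=O)OC/C=C(/C)CC[C@H]1O[C@]1(C)CO | intermediate
4 | (2Z)-5-[(2R,3S)-3-formyl-3-methyloxiran-2-yl]-3-methylpent-2-en-1-yl acetate | CC(=O)OC/C=C(/C)CC[C@H]1O[C@]1(C)C=O | intermediate
5 | allyl 4-methoxyphenyl ether, 1-methoxy-4-(prop-2-en-1-yloxy)benzene | C=CCOc1ccc(OC)cc1 | starting material
6 | [(2Z)-3-(4-methoxyphenoxy)prop-2-en-1-yl]diisopinocampheylborane (isopinocampheyl groups from (+)-α-pinene) | COc1ccc(O/C=C\CB([C@@H]2C[C@@H]3C[C@H]([C@H]2C)C3(C)C)[C@@H]2C[C@@H]3C[C@H]([C@H]2C)C3(C)C)cc1 | intermediate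
7 | O-diisopinocampheylboryl derivative (borinate ester) of 8 | CC(=O)OC/C=C(/C)CC[C@H]1O[C@]1(C)[C@@H](OB([C@@H]2C[C@@H]3C[C@H]([C@H]2C)C3(C)C)[C@@H]2C[C@@H]3C[C@H]([C@H]2C)C3(C)C)[C@H](Oc2ccc(OC)cc2)C=C | intermediate
8 | (2Z)-5-{(2R,3R)-3-[(1S,2R)-1-hydroxy-2-(4-methoxyphenoxy)but-3-en-1-yl]-3-methyloxiran-2-yl}-3-methylpent-2-en-1-yl acetate | CC(=O)OC/C=C(/C)CC[C@H]1O[C@]1(C)[C@@H](O)[C@H](Oc2ccc(OC)cc2)C=C | intermediate
9 | (2Z)-5-{(2R,3S)-3-[(1S,2R)-1-[(tert-butyldimethylsilyl)oxy]-2-(4-methoxyphenoxy)but-3-en-1-yl]-3-methyloxiran-2-yl}-3-methylpent-2-en-1-yl acetate | CC(=O)OC/C=C(/C)CC[C@H]1O[C@]1(C)[C@@H](O[Si](C)(C)C(C)(C)C)[C@H](Oc2ccc(OC)cc2)C=C | intermediate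
10 | (2Z)-5-{(2R,3S)-3-[(1S,2R)-1-[(tert-butyldimethylsilyl)oxy]-2-hydroxybut-3-en-1-yl]-3-methyloxiran-2-yl}-3-methylpent-2-en-1-yl acetate | CC(=O)OC/C=C(/C)CC[C@H]1O[C@]1(C)[C@@H](O[Si](C)(C)C(C)(C)C)[C@H](O)C=C | intermediate
11 | (2Z)-5-{(2R,3S)-3-[(1S,2R)-1-[(tert-butyldimethylsilyl)oxy]-2-[(2-methylpropanoyl)oxy]but-3-en-1-yl]-3-methyloxiran-2-yl}-3-methylpent-2-en-1-yl acetate | CC(=O)OC/C=C(/C)CC[C@H]1O[C@]1(C)[C@@H](O[Si](C)(C)C(C)(C)C)[C@H](OC(=O)C(C)C)C=C | intermediate
12 | (3R,4S)-4-[(tert-butyldimethylsilyl)oxy]-4-{(2S,3R)-3-[(3Z)-5-hydroxy-3-methylpent-3-en-1-yl]-2-methyloxiran-2-yl}but-1-en-3-yl 2-methylpropanoate | OC/C=C(/C)CC[C@H]1O[C@]1(C)[C@@H](O[Si](C)(C)C(C)(C)C)[C@H](OC(=O)C(C)C)C=C | intermediate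
13 | (3R,4S)-4-[(tert-butyldimethylsilyl)oxy]-4-{(2S,3R)-2-methyl-3-[(3Z)-3-methyl-5-oxopent-3-en-1-yl]oxiran-2-yl}but-1-en-3-yl 2-methylpropanoate | O=C/C=C(/C)CC[C@H]1O[C@]1(C)[C@@H](O[Si](C)(C)C(C)(C)C)[C@H](OC(=O)C(C)C)C=C | intermediate
14 | (3R,4S)-4-[(tert-butyldimethylsilyl)oxy]-4-{(2S,3R)-2-methyl-3-[(3Z)-3-methylhexa-3,5-dien-1-yl]oxiran-2-yl}but-1-en-3-yl 2-methylpropanoate | C=C/C=C(/C)CC[C@H]1O[C@]1(C)[C@@H](O[Si](C)(C)C(C)(C)C)[C@H](OC(=O)C(C)C)C=C | intermediate
15 | (1S,2S,3R,4Z,6Z,10R)-2-[(tert-butyldimethylsilyl)oxy]-1,7-dimethyl-11-oxabicyclo[8.1.0]undeca-4,6-dien-3-yl 2-methylpropanoate | C1C/C(C)=C\C=C/[C@@H](OC(=O)C(C)C)[C@H](O[Si](C)(C)C(C)(C)C)[C@@]2(C)O[C@@H]21 | intermediate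
16 | 2-bromoacrylic acid, 2-bromoprop-2-enoic acid | C=C(Br)C(=O)O | starting material
17 | bromo(1-carboxyethenyl)palladium, oxidative-addition complex (other ligands omitted) | C=C([Pd]Br)C(=O)O | intermediate
18 | six-membered oxapalladacycle, σ-allyl form: palladium on C6 and on the carboxylate oxygen, C7–C11 bond formed | C=C1C(=O)O[Pd][C@H]2/C=C(/C)CC[C@H]3O[C@]3(C)[C@@H](O[Si](C)(C)C(C)(C)C)[C@H](OC(=O)C(C)C)[C@@H]12 | intermediate
19 | (1R,4Z,6S,7S,8R,9S,10S)-9-[(tert-butyldimethylsilyl)oxy]-1,10-epoxy-8-(2-methylpropanoyloxy)germacra-4,11(13)-dien-12,6-olide, cis-fused | C=C1C(=O)O[C@H]2/C=C(/C)CC[C@H]3O[C@]3(C)[C@@H](O[Si](C)(C)C(C)(C)C)[C@H](OC(=O)C(C)C)[C@@H]12 | intermediate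
20 | CNP0110853.1, (1R,4Z,6S,7S,8R,9S,10R)-1,10-epoxy-9-hydroxy-8-(2-methylpropanoyloxy)germacra-4,11(13)-dien-12,6-olide, cis-fused | C=C1C(=O)O[C@H]2/C=C(/C)CC[C@H]3O[C@]3(C)[C@@H](O)[C@H](OC(=O)C(C)C)[C@@H]12 | target

**Totals**
Total step count: 13. Longest linear sequence: 13 steps (from 1).

**Steps most likely to fail**

1. Step 12 (proposed new method). What may go wrong: poor facial selectivity in the carbopalladation, β-hydride elimination from the allylpalladium intermediate before C–O bond formation, or ionization of the allylic isobutyrate by zerovalent palladium.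

2. Step 11. What may go wrong: oligomerization instead of ten-membered ring closure, metathesis at the internal C4=C5 bond with ring truncation, or formation of the E olefin. Fallback, setting out from 13 and coming back at 15: Wittig reaction of 13 with the ylide from (hex-5-en-1-yl)triphenylphosphonium bromide and NaN(SiMe3)2 would give the relay triene F1. In a relay ring-closing metathesis the catalyst loads on the unhindered terminal alkene, expels cyclopentene and is thereby placed on C6 intramolecularly before it closes onto the C7 vinyl group to give 15.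

3. Step 4. What may go wrong: erosion of diastereoselectivity because reagent control opposes the Felkin–Anh preference of the epoxy aldehyde, or Lewis-acid opening of the epoxide. Fallback, setting out from 2 and coming back at 9: the order of epoxidation and allylation is reversed. Oxidation of 2 with TEMPO and PhI(OAc)2 would give the achiral enal F2. The same alkoxyallylboration with 6, now without substrate bias, would pass through the borinate ester F3 to the bis-allylic alcohol F4. Silylation (TBSOTf, 2,6-lutidine) would give the silyl ether F5. Shi epoxidation (D-fructose-derived ketone, Oxone (2KHSO5·KHSO4·K2SO4), K2CO3, MeCN–dimethoxymethane–H2O, 0 °C) of the E-trisubstituted C1=C10 alkene under catalyst control, with the acetate-deactivated Z alkene and the vinyl group reacting more slowly, would then return to 9.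

**Further compounds**

F1 | step 11 | (3R,4S)-4-[(tert-butyldimethylsilyl)oxy]-4-{(2S,3R)-2-methyl-3-[(3Z,5Z)-3-methylundeca-3,5,10-trien-1-yl]oxiran-2-yl}but-1-en-3-yl 2-methylpropanoate | C=CCCC/C=C\C=C(\C)CC[C@H]1O[C@]1(C)[C@@H](O[Si](C)(C)C(C)(C)C)[C@H](OC(=O)C(C)C)C=C
F2 | step 4 | (2Z,6E)-3,7-dimethyl-8-oxoocta-2,6-dien-1-yl acetate | CC(=O)OC/C=C(/C)CC/C=C(\C)C=O
F3 | step 4 | O-diisopinocampheylboryl derivative (borinate ester) of F4 | CC(=O)OC/C=C(/C)CC/C=C(\C)[C@@H](OB([C@@H]1C[C@@H]2C[C@H]([C@H]1C)C2(C)C)[C@@H]1C[C@@H]2C[C@H]([C@H]1C)C2(C)C)[C@H](Oc1ccc(OC)cc1)C=C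
F4 | step 4 | (2Z,6E,8R,9R)-8-hydroxy-9-(4-methoxyphenoxy)-3,7-dimethylundeca-2,6,10-trien-1-yl acetate | CC(=O)OC/C=C(/C)CC/C=C(\C)[C@@H](O)[C@H](Oc1ccc(OC)cc1)C=C
F5 | step 4 | (2Z,6E,8R,9R)-8-[(tert-butyldimethylsilyl)oxy]-9-(4-methoxyphenoxy)-3,7-dimethylundeca-2,6,10-trien-1-yl acetate | CC(=O)OC/C=C(/C)CC/C=C(\C)[C@@H](O[Si](C)(C)C(C)(C)C)[C@H](Oc1ccc(OC)cc1)C=C
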